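The data were generated by integration for substances that don't exist, noise included.

Fed reagent cannot become target faster than it meets starting material, so reagent fed slowly need not be used up as it arrives.

| flask | starting material | reagent | second substrate | protic impurity | remark | time |
|---|---|---|---|---|---|---|
| Saturday's | 0.050 M | 0.95 equiv | 5 equiv | 1 mM | run made earlier |  |
| Wednesday's | 0.050 M | 0.64 equiv | 5 equiv | 1 mM | run made earlier |  |
| Tuesday's | 0.050 M | 1.4 equiv | 5 equiv | 1 mM | run made earlier |  |
| gamma | 0.050 M (fed, over 3.0 h) | 0.950 equiv | 5.00 equiv | 1.00 mM | all else is in the flask from the start; the feed brings no volume worth counting | 4.0 h |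
| delta | 0.050 M (fed, over 20 min) | 0.950 equiv | 5.00 equiv | 1.00 mM | all else is in the flask from the start; the feed brings no volume worth counting | 4.0 h |
| theta | 0.050 M | 0.950 equiv (fed, over 3.0 h) | 5.00 equiv | 1.00 mM | all else is in the flask from the start; the feed brings no volume worth counting | 4.0 h |
| beta | 0.050 M | 0.950 equiv | 5.00 equiv | 1.00 mM | everything together at the start | 4.0 h |

| run | time / h | target / % | starting material / % |
|---|---|---|---|
| Saturday's | 0.200 | 23.0 | 74.3 |
| Saturday's | 0.333 | 32.0 | 63.4 |
| Saturday's | 0.417 | 37.8 | 59.3 |
| Saturday's | 0.667 | 45.1 | 49.7 |
| Saturday's | 1.00 | 51.8 | 39.8 |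
| Saturday's | 1.50 | 57.6 | 31.5 |
| Saturday's | 2.50 | 61.3 | 21.6 |
| Wednesday's | 0.417 | 26.8 | 69.2 |
| Wednesday's | 0.667 | 33.1 | 60.1 |
| Wednesday's | 0.833 | 37.2 | 57.9 |
| Wednesday's | 1.33 | 38.6 | 48.8 |
| Wednesday's | 2.00 | 43.2 | 42.2 |
| Wednesday's | 3.00 | 41.7 | 34.8 |
| Wednesday's | 5.00 | 39.6 | 29.0 |
| Tuesday's | 0.667 | 58.6 | 33.0 |
| Tuesday's | 1.33 | 71.6 | 18.0 |
| Tuesday's | 2.00 | 76.3 | 11.1 |
| Tuesday's | 3.00 | 77.6 | 4.9 |
| Tuesday's | 4.00 | 78.2 | 3.2 |
| Tuesday's | 5.00 | 80.5 | 1.6 |

(scatter of a reading: 1 percentage point)

- which flask leads in amount of target, in percent of the starting material charged ("all alike" within 1.5 percentage points) (gamma / delta / theta / beta / all alike)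
- how much target is there at the end, in percent of the starting material charged: gamma
- how much target is there at the end, in percent of the starting material charged: delta
- how much target is there at the end, in percent of the starting material charged: theta
- how much target is there at the end, in percent of the starting material charged: beta

- percentages count the starting material that a species holds: one side product counts as two
- target is meant together with its idle adduct
- steps that have been proposed: second substrate + reagent -> second product; starting material + protic impurity -> quenched substrate; starting material + target -> side product; reagent + target <-> idle adduct; starting material + reagent -> target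

I read Saturday's run, with 0.95 equiv of reagent, as one second-order line: two readings of 1/c(starting material) gave a read rate constant of 0.00810 L mol⁻¹ s⁻¹. For theta I then reckoned the value 0.217 for the demand, the product of the standing fractions of starting material and reagent, both counted on the starting-material charge, at which making keeps pace with the feed; it is an inverse Damköhler number.

In my first round for theta, I took reagent as used up as fed, which gave 3.00% starting material at the feed's end. That required a reagent fraction of 7.23, more than the charge of 0.950, so the round failed. In my second round, I took the two partners as about equal, each at the square root of the demand, 46.6%. The same line over the remaining time gave 27.7% starting material as my estimate. Taking off quenched substrate and the gap of 15.1% read at Saturday's last reading, carried over unchanged, I put theta's target at 55.2%, less than the forecast's figure.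

The forecast named beta as leader, with gamma 50%, delta 61.5%, theta 60% and beta 62.5%, holding that in theta “conversion lags and starting material sits with target”.

The flasks gave gamma 47.7%, delta 58.8%, theta 54.7% and beta 60.6%, so beta led.

    second substrate + reagent → second product (k = 2.30 × 10⁻⁴ L mol⁻¹ s⁻¹)
    starting material + protic impurity → quenched substrate (k = 1.00 L mol⁻¹ s⁻¹)
    starting material + target → side product (k = 0.00110 L mol⁻¹ s⁻¹)
    reagent + target ⇌ idle adduct, settled at all times (K = 4.60 L mol⁻¹)
    starting material + reagent → target (k = 0.00970 L mol⁻¹ s⁻¹)

In theta, with a demand of 0.217, mean c(starting material) stood at 0.0348 M over the feed, and at 4.00 h the flask held 23.0% starting material and 14.9% of its reagent beside 54.7% target. In delta, where starting material was fed, the demand reckoned the same way was 2.06, above one, mean c(reagent) stood at 0.0420 M during the feed, and the flask ended at 58.8% target beside beta's 60.6%.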